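**Retrosynthetic overview**

1. Ring A (the benzene ring) is made last, by a Diels–Alder/retro-Diels–Alder reaction (loss of CO2) between a ring-B-fused 4-silyloxy-2-pyranone and an alkynyl pyranone that already carries the phenyl group and ring C.
2. The fused pyranone comes from a prochiral 5-silyloxycyclohexane-1,3-dione and a malonyl unit; its lactone C–O bond is closed enantioselectively, and this desymmetrisation sets the only stereocentre (C3 of the target).
3. The dione (ring B) comes from phloroglucinol by reduction and silylation.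
4. Ring C (the 4-hydroxy-2-pyranone on the alkyne) comes from phenylpropiolic acid and trimethyldioxinone by acylation and acylketene lactonisation.
5. Order of ring formation: ring B, sacrificial fused pyranone, ring C (separate branch), ring A; then desilylation.

Assumption: the target is the (3S)-enantiomer as read from the SMILES; bis(2,4,6-trichlorophenyl) malonate and both enantiomers of the isothiourea catalyst are taken as commercial.

**Route**

Step 1
Reactants: 1 phloroglucinol (benzene-1,3,5-triol)
Product: 2 dihydrophloroglucinol (5-hydroxycyclohexane-1,3-dione)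
Conditions: NaBH4 (1.0 equiv), H2O, 0 °C to rt, 2 h; Dowex 50W (H+ form) to pH 4; lyophilise
Reagents that add atoms: none
Why: Hydride reduction of one C=O of the cyclohexane-1,3,5-trione tautomer (known preparation of dihydrophloroglucinol); the product is protected from over-reduction as its enolate, and no stereocentre arises because C5 lies on the mirror plane of the dione.

Step 2
Reactants: 2 dihydrophloroglucinol
Product: 4 silyl ether 5-[(tert-butyldimethylsilyl)oxy]cyclohexane-1,3-dione, via bis-silyl enol ether 3 (not isolated)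
Conditions: t-BuMe2SiCl (2.5 equiv), imidazole (5 equiv), DMF, 0 °C to rt; then THF/1 M aq. HCl, 0 °C, 15 min
Reagents that add atoms: tert-butyldimethylsilyl chloride, CC(C)(C)[Si](C)(C)Cl
Why: Standard imidazole-promoted silylation of the alcohol and the enol, then selective hydrolysis of the labile vinylogous silyl ester with cold dilute acid, which leaves the secondary silyl ether; the product is still achiral (prochiral at C5).

Step 3
Reactants: 4 silyl ether, 5 bis(2,4,6-trichlorophenyl) malonate
Product: 7 fused pyranone (7S)-7-[(tert-butyldimethylsilyl)oxy]-4-hydroxy-7,8-dihydro-2H-chromene-2,5(6H)-dione, via triketo aryl ester 6 (not isolated)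
Conditions: 5 (1.05 equiv, added over 2 h), cis-3-isopropyl-2-phenyl-3,4-dihydro-2H-benzo[4,5]thiazolo[3,2-a]pyrimidine (isothiourea HyperBTM, 10 mol %, the enantiomer that gives the (7S)-lactone), i-Pr2NEt (2.5 equiv), CH2Cl2, −20 °C to rt, 24 h; 1 M HCl wash; recrystallise to raise ee
Reagents that add atoms: none
Why: Proposed new method: isothiourea-catalysed desymmetrising malonylation–lactonisation (formal [3+3] pyranone annulation), in which the Lewis base is acylated by the aryl ester and passes the malonyl unit to C2 of the dione enolate (O-acylation is reversible through the catalyst) to give prochiral 6, then activates the second aryl ester as an acyl isothiouronium whose carbonyl carbon is attacked by only one of the two enantiotopic enol oxygens, because the phenyl group of the catalyst leaves one face of the acyl unit open and the silyloxy group blocks one face of the half-chair; this C–O bond formation decides which carbonyl becomes the enol-lactone carbon and so sets C7 as (S), release of 7 as its vinylogous carboxylate makes it irreversible, and the uncatalysed condensation of 4 with 5 needs about 150 °C so no racemic background is expected; the closest known reaction types are the isothiourea-catalysed Michael addition–lactonisation of α,β-unsaturated aryl esters with 1,3-dicarbonyls (same catalyst-releasing enol lactonisation) and the isothiourea-catalysed acylative desymmetrisation of prochiral diols; the sense of induction cannot be predicted with confidence and must be checked.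

Step 4
Reactants: 8 3-phenylpropiolic acid, 9 2,2,6-trimethyl-4H-1,3-dioxin-4-one
Product: 12 keto-dioxinone 2,2-dimethyl-6-(2-oxo-4-phenylbut-3-yn-1-yl)-4H-1,3-dioxin-4-one, via 3-phenylpropioloyl chloride 10 (not isolated), via lithium dienolate 11 (not isolated)
Conditions: 8, (COCl)2 (1.2 equiv), DMF (cat.), CH2Cl2, 0 °C to rt, evaporate; separately 9 (2.0 equiv), LiN(SiMe3)2 (2.1 equiv), THF, −78 °C, 45 min; add 10, −78 °C, 1 h; aq. NH4Cl then 1 M HCl
Reagents that add atoms: none
Why: Vinylogous Claisen-type γ-acylation of the dioxinone lithium dienolate with an acid chloride (established keto-dioxinone synthesis); the second equivalent of dienolate deprotonates the acidic product, which protects the ynone from conjugate addition; no stereocentre.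

Step 5
Reactants: 12 keto-dioxinone
Product: 14 alkynyl pyranone 4-hydroxy-6-(phenylethynyl)-2H-pyran-2-one, via acylketene 13 (not isolated)
Conditions: toluene, 110 °C, 1 h (acetone distilled off); crystallise on cooling
Reagents that add atoms: none
Why: Thermal retro-[4+2] of the dioxinone releases acetone and acylketene 13, which closes by attack of the ynone enol oxygen on the ketene carbon (oxa-6π electrocyclisation, C–O bond) to give ring C, the standard 4-hydroxy-2-pyranone synthesis.

Step 6
Reactants: 7 fused pyranone, 14 alkynyl pyranone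
Product: 19 silyl-protected wailupemycin F (3S)-3-[(tert-butyldimethylsilyl)oxy]-8-hydroxy-5-(4-hydroxy-2-oxo-2H-pyran-6-yl)-6-phenyl-3,4-dihydronaphthalen-1(2H)-one, via diene silyl ether 15 (not isolated), via alkyne silyl ether 16 (not isolated), via bridged lactone 17 (not isolated), via disilylated arene 18 (not isolated)
Conditions: 14 (3 equiv), N,O-bis(trimethylsilyl)acetamide (8 equiv), mesitylene, 155 °C, sealed tube, 36 h; then THF/1 M aq. citric acid, rt, 30 min
Reagents that add atoms: none
Why: Diels–Alder/retro-Diels–Alder benzannulation of a fused 2-pyranone with an alkyne (known for 5-oxo-tetrahydrochromen-2-ones, which give 1-tetralones): in situ silylation removes the acidic OH groups and makes the diene electron-rich, the polarity-matched cycloaddition joins nucleophilic C3 of 15 to the phenyl-bearing alkyne carbon (the vinylogous acceptor position of 16) and electrophilic C8a to the pyranonyl-bearing carbon, and loss of CO2 from 17 forms ring A with OH, phenyl and pyranonyl in the required positions; the stereocentre is remote from every bond change and is retained.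

Step 7
Reactants: 19 silyl-protected wailupemycin F
Product: 20 wailupemycin F (3S)-3,8-dihydroxy-5-(4-hydroxy-2-oxo-2H-pyran-6-yl)-6-phenyl-3,4-dihydronaphthalen-1(2H)-one
Conditions: HF·pyridine, THF/pyridine, 0 °C to rt, 6 h; pH 7 phosphate buffer work-up
Reagents that add atoms: none
Why: Fluoride-mediated cleavage of the secondary silyl ether in a buffered, non-basic medium, which avoids E1cB dehydration of the β-hydroxy ketone to the naphthol; no bond to C3 is broken, so the (S) configuration is kept.

**Compound list**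

1 | phloroglucinol (benzene-1,3,5-triol) | Oc1cc(O)cc(O)c1 | starting material
2 | dihydrophloroglucinol (5-hydroxycyclohexane-1,3-dione, achiral) | O=C1CC(O)CC(=O)C1 | intermediate
3 | 3,5-bis[(tert-butyldimethylsilyl)oxy]cyclohex-2-en-1-one (racemic, not isolated) | O=C1C=C(O[Si](C)(C)C(C)(C)C)CC(O[Si](C)(C)C(C)(C)C)C1 | intermediate
4 | 5-[(tert-butyldimethylsilyl)oxy]cyclohexane-1,3-dione (achiral, prochiral at C5) | O=C1CC(O[Si](C)(C)C(C)(C)C)CC(=O)C1 | intermediate
5 | bis(2,4,6-trichlorophenyl) malonate | O=C(CC(=O)Oc1c(Cl)cc(Cl)cc1Cl)Oc1c(Cl)cc(Cl)cc1Cl | starting material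
6 | 2,4,6-trichlorophenyl 3-{4-[(tert-butyldimethylsilyl)oxy]-2,6-dioxocyclohexylidene}-3-hydroxypropanoate (enol form of the triketo ester, achiral, not isolated) | O=C1CC(O[Si](C)(C)C(C)(C)C)CC(=O)C1=C(O)CC(=O)Oc1c(Cl)cc(Cl)cc1Cl | intermediate
7 | (7S)-7-[(tert-butyldimethylsilyl)oxy]-4-hydroxy-7,8-dihydro-2H-chromene-2,5(6H)-dione | O=C1C[C@@H](O[Si](C)(C)C(C)(C)C)CC2=C1C(O)=CC(=O)O2 | intermediate
8 | 3-phenylpropiolic acid | OC(=O)C#Cc1ccccc1 | starting material
9 | 2,2,6-trimethyl-4H-1,3-dioxin-4-one | CC1=CC(=O)OC(C)(C)O1 | starting material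
10 | 3-phenylpropioloyl chloride (not isolated) | O=C(Cl)C#Cc1ccccc1 | intermediate
11 | lithium 2,2-dimethyl-6-methylidene-6H-1,3-dioxin-4-olate (not isolated) | [Li+].[O-]C1=CC(=C)OC(C)(C)O1 | intermediate
12 | 2,2-dimethyl-6-(2-oxo-4-phenylbut-3-yn-1-yl)-4H-1,3-dioxin-4-one | CC1(C)OC(=O)C=C(CC(=O)C#Cc2ccccc2)O1 | intermediate
13 | 7-phenylhept-1-en-6-yne-1,3,5-trione (acylketene, not isolated) | O=C=CC(=O)CC(=O)C#Cc1ccccc1 | intermediate
14 | 4-hydroxy-6-(phenylethynyl)-2H-pyran-2-one | O=c1cc(O)cc(C#Cc2ccccc2)o1 | intermediate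
15 | (7S)-7-[(tert-butyldimethylsilyl)oxy]-4-[(trimethylsilyl)oxy]-7,8-dihydro-2H-chromene-2,5(6H)-dione (not isolated) | O=C1C[C@@H](O[Si](C)(C)C(C)(C)C)CC2=C1C(O[Si](C)(C)C)=CC(=O)O2 | intermediate
16 | 6-(phenylethynyl)-4-[(trimethylsilyl)oxy]-2H-pyran-2-one (not isolated) | O=c1cc(O[Si](C)(C)C)cc(C#Cc2ccccc2)o1 | intermediate
17 | bridged lactone: [4+2] adduct of the alkyne of 16 across C3 and C8a of 15 (2-oxabicyclo[2.2.2]octa-5,7-dien-3-one fused to ring B; both bridgehead diastereomers; silyloxy-bearing centre as in 7; not isolated) | O=C1C[C@@H](O[Si](C)(C)C(C)(C)C)CC23OC(=O)C(C(O[Si](C)(C)C)=C12)C(c1ccccc1)=C3c1cc(O[Si](C)(C)C)cc(=O)o1 | intermediate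
18 | (3S)-3-[(tert-butyldimethylsilyl)oxy]-6-phenyl-8-[(trimethylsilyl)oxy]-5-{2-oxo-4-[(trimethylsilyl)oxy]-2H-pyran-6-yl}-3,4-dihydronaphthalen-1(2H)-one (not isolated) | O=C1C[C@@H](O[Si](C)(C)C(C)(C)C)Cc2c1c(O[Si](C)(C)C)cc(-c1ccccc1)c2-c1cc(O[Si](C)(C)C)cc(=O)o1 | intermediate
19 | (3S)-3-[(tert-butyldimethylsilyl)oxy]-8-hydroxy-5-(4-hydroxy-2-oxo-2H-pyran-6-yl)-6-phenyl-3,4-dihydronaphthalen-1(2H)-one | O=C1C[C@@H](O[Si](C)(C)C(C)(C)C)Cc2c1c(O)cc(-c1ccccc1)c2-c1cc(O)cc(=O)o1 | intermediate
20 | wailupemycin F, (3S)-3,8-dihydroxy-5-(4-hydroxy-2-oxo-2H-pyran-6-yl)-6-phenyl-3,4-dihydronaphthalen-1(2H)-one | O=C1C[C@@H](O)Cc2c1c(O)cc(-c1ccccc1)c2-c1cc(O)cc(=O)o1 | target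

**Step count and risks**

Total steps: 7. Longest linear sequence: 5 (steps 1, 2, 3, 6, 7); steps 4 and 5 form the second branch, which joins at step 6.

Three steps most likely to fail:

- **Step 3 (the proposed new step).** The prochiral centre is remote from the reacting oxygens, so the ee may be low, and the malonate may self-condense. The fallback uses known chemistry, sets out from 4 and 5 and returns at 7. Heat 4 with 5 without catalyst in bromobenzene at 150 °C (thermal cyclocondensation of a 1,3-dione with an aryl malonate) to obtain racemic 7-[(tert-butyldimethylsilyl)oxy]-4-hydroxy-7,8-dihydro-2H-chromene-2,5(6H)-dione F1. Separate it by preparative chiral supercritical-fluid chromatography on an amylose carbamate phase, discard the (7R)-enantiomer F2 and carry the (7S)-enantiomer on as 7.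

- **Step 4.** The ynoyl chloride and the ynone product can suffer conjugate addition, O-acylation or double acylation. The fallback sets out from 9 and returns at 12. Convert 9 into silyl dienol ether F3 (LiN(SiMe3)2, Me3SiCl, THF, −78 °C). Add it to commercial 3-phenylprop-2-ynal in a vinylogous Mukaiyama aldol reaction (BF3·OEt2, CH2Cl2, −78 °C) to give racemic propargylic alcohol F4. Oxidise with MnO2 in CH2Cl2 to the ynone 12.

- **Step 6.** The pyranone ring of 16 is itself a diene and can consume the alkyne, the cycloaddition may be slow, and prolonged heating may cost the silyloxy group. The fallback sets out from 7 (silylated in situ to 15 as in step 6) and returns at 19; it builds ring C after ring A. Heat 15 with commercial 3-phenylprop-2-ynal (a more reactive dienophile with no diene unit and the same polarity, hence the same regiochemistry) in toluene at 110–130 °C. The bridged lactone F5 loses CO2 to give silylated aldehyde F6, and citric acid work-up gives aldehyde F7. Chemoselective vinylogous Mukaiyama aldol addition of silyl dienol ether F3 (BF3·OEt2, CH2Cl2, −78 °C; the hydrogen-bonded aryl ketone is far less electrophilic and should not react) gives benzylic alcohol F8 as a mixture of carbinol epimers. MnO2 oxidation gives keto-dioxinone F9. Heating in toluene at 110 °C closes ring C by the same acylketene lactonisation as in step 5 and delivers 19.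

**Further compounds**

F1 | step 3 | racemic 7-[(tert-butyldimethylsilyl)oxy]-4-hydroxy-7,8-dihydro-2H-chromene-2,5(6H)-dione | O=C1CC(O[Si](C)(C)C(C)(C)C)CC2=C1C(O)=CC(=O)O2
F2 | step 3 | (7R)-7-[(tert-butyldimethylsilyl)oxy]-4-hydroxy-7,8-dihydro-2H-chromene-2,5(6H)-dione | O=C1C[C@H](O[Si](C)(C)C(C)(C)C)CC2=C1C(O)=CC(=O)O2
F3 | step 4 | [(2,2-dimethyl-6-methylidene-6H-1,3-dioxin-4-yl)oxy]trimethylsilane | C=C1C=C(O[Si](C)(C)C)OC(C)(C)O1
F4 | step 4 | racemic 6-(2-hydroxy-4-phenylbut-3-yn-1-yl)-2,2-dimethyl-4H-1,3-dioxin-4-one | CC1(C)OC(=O)C=C(CC(O)C#Cc2ccccc2)O1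
F5 | step 6 | bridged lactone: [4+2] adduct of 3-phenylprop-2-ynal across C3 and C8a of 15 (both bridgehead diastereomers) | O=C1C[C@@H](O[Si](C)(C)C(C)(C)C)CC23OC(=O)C(C(O[Si](C)(C)C)=C12)C(c1ccccc1)=C3C=O
F6 | step 6 | (7S)-7-[(tert-butyldimethylsilyl)oxy]-5-oxo-2-phenyl-4-[(trimethylsilyl)oxy]-5,6,7,8-tetrahydronaphthalene-1-carbaldehyde | O=C1C[C@@H](O[Si](C)(C)C(C)(C)C)Cc2c1c(O[Si](C)(C)C)cc(-c1ccccc1)c2C=O
F7 | step 6 | (7S)-7-[(tert-butyldimethylsilyl)oxy]-4-hydroxy-5-oxo-2-phenyl-5,6,7,8-tetrahydronaphthalene-1-carbaldehyde | O=C1C[C@@H](O[Si](C)(C)C(C)(C)C)Cc2c1c(O)cc(-c1ccccc1)c2C=O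
F8 | step 6 | 6-{2-[(7S)-7-[(tert-butyldimethylsilyl)oxy]-4-hydroxy-5-oxo-2-phenyl-5,6,7,8-tetrahydronaphthalen-1-yl]-2-hydroxyethyl}-2,2-dimethyl-4H-1,3-dioxin-4-one (both carbinol epimers) | O=C1C[C@@H](O[Si](C)(C)C(C)(C)C)Cc2c1c(O)cc(-c1ccccc1)c2C(O)CC1=CC(=O)OC(C)(C)O1
F9 | step 6 | 6-{2-[(7S)-7-[(tert-butyldimethylsilyl)oxy]-4-hydroxy-5-oxo-2-phenyl-5,6,7,8-tetrahydronaphthalen-1-yl]-2-oxoethyl}-2,2-dimethyl-4H-1,3-dioxin-4-one | O=C1C[C@@H](O[Si](C)(C)C(C)(C)C)Cc2c1c(O)cc(-c1ccccc1)c2C(=O)CC1=CC(=O)OC(C)(C)O1
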